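(All runs stem from a simulated flask from invented constants, and the scatter is random.)

I had no rate constants for this chemistry, so I reckoned with what was left, not with what was made.

| setting | Thursday's | Monday's | Friday's | Saturday's | south-west | south-east | north-west |
|---|---|---|---|---|---|---|---|
| substrate | 0.20 M | 0.20 M | 0.20 M | 0.30 M | 0.20 M (fed, over 10 min) | 0.20 M | 0.20 M |
| partner | 1.3 equiv | 0.65 equiv | 2.6 equiv | 1.3 equiv | 1.30 equiv | 1.30 equiv | 1.30 equiv |
| reagent | 1.8 equiv | 1.8 equiv | 1.8 equiv | 1.8 equiv | 1.80 equiv | 1.80 equiv (fed, over 10 min) | 1.80 equiv |
| protic impurity | 0.060 M | 0.060 M | 0.060 M | 0.060 M | 0.0600 M | 0.0600 M | 0.0600 M |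
| remark | run made earlier | run made earlier | run made earlier | run made earlier | all else is in the flask from the start; the feed brings no volume worth counting | all else is in the flask from the start; the feed brings no volume worth counting | everything together at the start |
| time |  |  |  |  | 12 min | 12 min | 12 min |

- Thursday's (time / min: target / %, over-reaction product / %): 2.00: 2.2, 0; 4.00: 7.8, 0.3; 5.00: 10.2, 0.3; 8.00: 16.5, 1.3
- Monday's (time / min: target / %, over-reaction product / %): 4.00: 3.7, 0.9; 8.00: 9.5, 1.5; 10.0: 11.3, 1.9; 15.0: 13.7, 4.8
- Friday's (time / min: target / %, over-reaction product / %): 1.00: 0.9, 0.6; 2.50: 6.0, 0; 6.00: 21.6, 0.6; 15.0: 40.5, 3.8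
- Saturday's (time / min: target / %, over-reaction product / %): 4.00: 13.8, 1.5; 8.00: 23.6, 5.3; 10.0: 26.9, 8.0; 15.0: 31.8, 11.1

(readings scatter by 0.5 percentage points)

- a reading or a percentage of target counts all its forms, free or not

- which flask leads in share of target in target plus over-reaction product ("all alike" within 1.5 percentage points) (south-west / south-east / north-west / all alike)
- share of target in target plus over-reaction product at the end, south-west
- share of target in target plus over-reaction product at the end, south-east
- share of target in target plus over-reaction product at the end, north-west

The three flasks each charge [reagent] minus [protic impurity] = 0.300 M. I called this the surplus: the reagent left once the protic impurity has taken its share, one for one as I assumed. Saturday's charge left 0.480 M.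

The loss ratio is over-reaction product per target. It read 0.0788 in Thursday's run at 8.00 min and 0.225 in Saturday's at 8.00 min. That factor of 2.86 lay close to the squared surplus ratio, 2.56, so I let the loss ratio follow the surplus squared, with equivalents and impurity held. Within Saturday's run it reached twice its value at 4.00 min, so I let it grow with time too.

For north-west, Thursday's reading gave 0.118 at 12 min, a share of target (the selectivity) of 89.4 %. But that over-reaction reading was 1.3 %, with a scatter of 0.5 percentage points. So I reforged the link from Saturday's 8.0 % at 10.0 min. This gave a ratio of 0.139 and a share of 87.8 % for north-west.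

South-west kept the surplus, but its substrate came in 5.00 min late on average. Its target aged 7.00 min, so I reckoned 92.5 %. In south-east the feed had delivered the impurity's amount by 1.67 min. The surplus then climbed to 0.300 M at 10 min, a mean of 0.154 M over the run, counting no other use. Squared, that gave 96.4 %.

The forecast chose south-east, with 91.5 % for south-west, 95.5 % for south-east and 88 % for north-west. Its grounds for south-east were “reagent feed first titrates impurity, then free reagent stays scarce until late”. My south-west and south-east numbers lay higher.

south-east led with 92.8 %, against 90.5 % in south-west and 84.0 % in north-west.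

    open intermediate + second intermediate → target (k = 1.30 M⁻¹ min⁻¹)
    substrate + target ⇌ idle adduct, settled at all times (K = 65.0 M⁻¹)
    reagent + target → over-reaction product (k = 0.960 M⁻¹ min⁻¹)
    substrate + reagent → open intermediate (k = 3.40 M⁻¹ min⁻¹)
    reagent + partner → second intermediate (k = 0.330 M⁻¹ min⁻¹)
    reagent + protic impurity → quenched reagent (k = 19.0 M⁻¹ min⁻¹)

In north-west the quenched reagent stood at 0.0600 M at 12.0 min, level with the 0.0600 M charged, so the impurity's share was one for one, as I had assumed. But the surplus is a sum on the charge: the reagent left in north-west at 12.0 min was 9.19 % of its charge. That flask's loss ratio was 0.191, higher than my 0.139. A neighbour of north-west with 0.12 M of substrate, equivalents and time held, has a surplus of 0.156 M. Scaling 0.191 by the surplus squared gives 0.0516, a share of 95.1 %. That neighbour gave 93.0 %.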